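**Target (17):** 2-[(3R,5S)-5-[(8E,10E,12E)-hexadeca-8,10,12-trien-1-yl]-3,5-dimethyl-1,2-dioxolan-3-yl]acetic acid. It has one ring (1,2-dioxolane) and two quaternary stereocentres, C3 (R) and C5 (S), with CH2CO2H trans to the long chain.

## Retrosynthetic overview

1. Last C–C bond: B-alkyl Suzuki coupling of the terminal alkene of dioxolane ester 12 with iodotriene 14 (from heptadienal 13), then saponification in the same flask.
2. C3: addition of a silyl ketene acetal to the peroxycarbenium ion from 1,2-dioxolan-3-ol 10.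
3. Key step (C5 and the peroxide ring): perhydrolytic ring expansion of the (R)-methylideneoxetane 8 with H2O2, with inversion; 8 comes from β-lactone 7 by methylenation.
4. 7 comes from carbonylative ring expansion of (R)-epoxide 6, made by catalytic asymmetric CH2 transfer to dec-9-en-2-one 5 (hydrazone 1 + bromide 2).
5. Ring order: oxirane → oxetan-2-one → methylideneoxetane → 1,2-dioxolane (the only ring of the target).

Assumption: the (R)-binaphtholate catalyst in step 2 is taken to deliver CH2 to the Si face of ketone 5 (by analogy with aryl methyl ketones); if a calibration run shows the opposite sense, the (S)-ligand is used and nothing else changes.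

## Route

Step 1
Reactants: 1 acetone N,N-dimethylhydrazone; 2 7-bromohept-1-ene
Product: 5 dec-9-en-2-one, via lithio hydrazone 3 (not isolated), via alkylated hydrazone 4 (not isolated)
Conditions: n-BuLi, THF, −78 → 0 °C; then 2, 0 °C → rt; then aq. oxalic acid, Et2O, rt
Reagents that add atoms: water, O
Why: Corey–Enders-type alkylation of the lithio azaenolate of a symmetrical ketone hydrazone with a primary bromide gives clean monoalkylation, and mild acid hydrolysis of the C=N bond frees the methyl ketone; no stereocentre is formed.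

Step 2
Reactants: 5 dec-9-en-2-one
Product: 6 (R)-2-methyl-2-(oct-7-en-1-yl)oxirane
Conditions: Me3S(O)I, NaH, THF (ylide, 1.2 equiv); LaLi3[(R)-binaphtholate]3 (5 mol %), (2,4,6-(MeO)3C6H2)3P=O (5 mol %), 5 Å MS, THF, rt
Reagents that add atoms: trimethylsulfoxonium iodide (CH2 through its ylide), C[S+](C)(C)=O.[I-]
Why: Catalytic asymmetric Corey–Chaykovsky epoxidation; the La/Li binaphtholate–phosphine oxide complex binds ketone and ylide, tells methyl from the long alkyl group and transfers CH2 to the Si face, setting the quaternary carbon as R (about 90–95 % ee expected for an unbranched alkyl methyl ketone, checked by chiral GC), while the terminal alkene is inert.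

Step 3
Reactants: 6 (R)-2-methyl-2-(oct-7-en-1-yl)oxirane
Product: 7 (R)-4-methyl-4-(oct-7-en-1-yl)oxetan-2-one
Conditions: [(salph)Al(THF)2][Co(CO)4] (5 mol %; salph = N,N'-o-phenylenebis(3,5-di-tert-butylsalicylideneiminate)), CO (60 bar), Et2O, 22–40 °C
Reagents that add atoms: carbon monoxide, [C-]#[O+]
Why: Lewis acid/cobaltate carbonylative ring expansion of a 2,2-disubstituted epoxide; [Co(CO)4]− opens the activated epoxide at the unsubstituted CH2, CO inserts and the aluminium alkoxide closes the lactone, so the C–O bond at the quaternary carbon is never broken and R is retained.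

Step 4
Reactants: 7 (R)-4-methyl-4-(oct-7-en-1-yl)oxetan-2-one
Product: 8 (R)-2-methyl-4-methylidene-2-(oct-7-en-1-yl)oxetane
Conditions: Cp2TiMe2 (2.5 equiv), toluene, 75 °C, dark; basic alumina
Reagents that add atoms: dimethyltitanocene, C[Ti](C)(C1C=CC=C1)C1C=CC=C1
Why: Petasis methylenation; thermally generated Cp2Ti=CH2 olefinates the lactone carbonyl under neutral conditions that leave the strained ring, the remote alkene and the stereocentre untouched.

Step 5
Reactants: 8 (R)-2-methyl-4-methylidene-2-(oct-7-en-1-yl)oxetane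
Product: 10 (5S)-3,5-dimethyl-5-(oct-7-en-1-yl)-1,2-dioxolan-3-ol (both C3 epimers), via hydroperoxy ketone 9 (not isolated)
Conditions: H2O2 (anhydrous, ca. 2 M in Et2O, 10 equiv), TMSOTf (0.2 equiv), Et2O, −78 → −40 °C, slow addition of 8, blast shield; NaHCO3 quench
Reagents that add atoms: hydrogen peroxide, OO
Why: Proposed new method: C-protonation of the exocyclic enol ether (TfOH from TMSOTf/H2O2) gives a 2-methyloxetan-2-ylium ion, a strained O-alkylated ketone whose O–C(quaternary) bond is the leaving bond; H2O2 attacks the quaternary carbon from the rear in a loose SN2 with inversion, (R)-8 → (S)-9, and the released methyl ketone is captured by the new OOH to close the peroxyhemiketal (5S)-10, so the old ring oxygen ends as the exocyclic OH and the O–O unit takes its place in a four- to five-membered ring expansion; reversible Markovnikov perhydration of the enol ether drains back through the same cation; the closest known reaction types are the Lewis-acid perhydrolysis of 2,2-disubstituted oxetanes at the tertiary carbon with inversion and the nucleophilic opening of 2-methylideneoxetanes at the ring carbon remote from the enol ether with release of a ketone.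

Step 6
Reactants: 10 (5S)-3,5-dimethyl-5-(oct-7-en-1-yl)-1,2-dioxolan-3-ol
Product: 12 methyl 2-[(3R,5S)-3,5-dimethyl-5-(oct-7-en-1-yl)-1,2-dioxolan-3-yl]acetate, via silyl peroxyketal 11 (not isolated)
Conditions: CH2=C(OMe)OSiMe3 (3 equiv), TMSOTf (0.3 equiv), CH2Cl2, −78 → −40 °C; C3 epimers separated on silica (HPLC if needed)
Reagents that add atoms: 1-methoxy-1-(trimethylsilyloxy)ethene, C=C(OC)O[Si](C)(C)C
Why: Mukaiyama-type SN1 substitution at a peroxyketal; the first equivalent of ketene acetal silylates the hemiketal OH, TMSOTf ionises 11 to the 3-methyl-1,2-dioxolan-3-ylium (peroxycarbenium) ion, and the ketene acetal adds to the face anti to the longer C5 chain to give 3R; the inherent bias is small (about 2:1 expected), so the epimers are separated.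

Step 7
Reactants: 13 (2E,4E)-hepta-2,4-dienal
Product: 14 (1E,3E,5E)-1-iodoocta-1,3,5-triene
Conditions: CHI3 (2 equiv), CrCl2 (6 equiv), THF/1,4-dioxane 1:6, 0 °C → rt, dark; used at once
Reagents that add atoms: iodoform, IC(I)I
Why: Takai iodo-olefination; the geminal dichromium species from CHI3 and CrCl2 adds to the aldehyde and eliminates through the less hindered arrangement to give the E vinyl iodide, extending the E,E-dienal to the E,E,E-iodotriene.

Step 8
Reactants: 12 methyl 2-[(3R,5S)-3,5-dimethyl-5-(oct-7-en-1-yl)-1,2-dioxolan-3-yl]acetate; 14 (1E,3E,5E)-1-iodoocta-1,3,5-triene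
Product: 17 2-[(3R,5S)-5-[(8E,10E,12E)-hexadeca-8,10,12-trien-1-yl]-3,5-dimethyl-1,2-dioxolan-3-yl]acetic acid, via alkylborane 15 (not isolated), via triene methyl ester 16 (not isolated)
Conditions: 9-BBN-H (1.5 equiv), THF, 0 °C → rt; then 14, Pd(dppf)Cl2 (5 mol %), AsPh3 (10 mol %), 3 M aq NaOH, THF/DMF, rt, dark; then NaOH, MeOH/H2O, rt; dilute HCl to pH 4
Reagents that add atoms: sodium hydroxide (O of the carboxylic OH), [Na+].[OH-]
Why: B-alkyl Suzuki–Miyaura coupling followed by saponification in the same flask; 9-BBN adds anti-Markovnikov to the terminal alkene only, the sp3 borane couples with retention of the E geometry of the iodide, and hydroxide cleaves the methyl ester, while the tetrasubstituted dialkyl peroxide has no α-hydrogen and neither quaternary stereocentre is touched.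

## Compound list

1 | acetone N,N-dimethylhydrazone | CC(C)=NN(C)C | starting material
2 | 7-bromohept-1-ene | C=CCCCCCBr | starting material
3 | lithiated acetone N,N-dimethylhydrazone | [Li]CC(C)=NN(C)C | intermediate (not isolated)
4 | dec-9-en-2-one N,N-dimethylhydrazone | C=CCCCCCCC(C)=NN(C)C | intermediate (not isolated)
5 | dec-9-en-2-one | C=CCCCCCCC(C)=O | intermediate
6 | (R)-2-methyl-2-(oct-7-en-1-yl)oxirane | C=CCCCCCC[C@]1(C)CO1 | intermediate
7 | (R)-4-methyl-4-(oct-7-en-1-yl)oxetan-2-one | C=CCCCCCC[C@]1(C)CC(=O)O1 | intermediate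
8 | (R)-2-methyl-4-methylidene-2-(oct-7-en-1-yl)oxetane | C=CCCCCCC[C@]1(C)CC(=C)O1 | intermediate
9 | (S)-4-hydroperoxy-4-methyldodec-11-en-2-one | C=CCCCCCC[C@](C)(OO)CC(C)=O | intermediate (not isolated)
10 | (5S)-3,5-dimethyl-5-(oct-7-en-1-yl)-1,2-dioxolan-3-ol (C3 epimers) | C=CCCCCCC[C@@]1(C)CC(C)(O)OO1 | intermediate
11 | {[(5S)-3,5-dimethyl-5-(oct-7-en-1-yl)-1,2-dioxolan-3-yl]oxy}trimethylsilane | C=CCCCCCC[C@@]1(C)CC(C)(O[Si](C)(C)C)OO1 | intermediate (not isolated)
12 | methyl 2-[(3R,5S)-3,5-dimethyl-5-(oct-7-en-1-yl)-1,2-dioxolan-3-yl]acetate | C=CCCCCCC[C@@]1(C)C[C@](C)(CC(=O)OC)OO1 | intermediate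
13 | (2E,4E)-hepta-2,4-dienal | CC/C=C/C=C/C=O | starting material
14 | (1E,3E,5E)-1-iodoocta-1,3,5-triene | CC/C=C/C=C/C=C/I | intermediate
15 | methyl 2-[(3R,5S)-5-[8-(9-borabicyclo[3.3.1]nonan-9-yl)octyl]-3,5-dimethyl-1,2-dioxolan-3-yl]acetate | C1CCC2CCCC1B2CCCCCCCC[C@@]1(C)C[C@](C)(CC(=O)OC)OO1 | intermediate (not isolated)
16 | methyl 2-[(3R,5S)-5-[(8E,10E,12E)-hexadeca-8,10,12-trien-1-yl]-3,5-dimethyl-1,2-dioxolan-3-yl]acetate | CC/C=C/C=C/C=C/CCCCCCCC[C@@]1(C)C[C@](C)(CC(=O)OC)OO1 | intermediate (not isolated)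
17 | 2-[(3R,5S)-5-[(8E,10E,12E)-hexadeca-8,10,12-trien-1-yl]-3,5-dimethyl-1,2-dioxolan-3-yl]acetic acid | CC/C=C/C=C/C=C/CCCCCCCC[C@@]1(C)C[C@](C)(CC(=O)O)OO1 | target

## Step count and risks

Total steps: 8 (steps 1–6 and 8 are linear; step 7 is a one-step side branch). Longest linear sequence: 7.

**Step 5 (proposed new ring expansion).** Risks: ionisation at the tertiary carbon (SN1) would erode ee or give the enone by elimination, and traces of water would give the hydroxy ketone. The ee of 10 is read on ester 12 by chiral HPLC. The fallback is known chemistry; it sets out from 8 and comes back at 10. The enol ether of 8 is hydrolysed (PPTS, wet THF) to (R)-4-hydroxy-4-methyldodec-11-en-2-one F1. NaBH4 gives (4R)-4-methyldodec-11-ene-2,4-diol F2. TsCl/pyridine sulfonylates only the secondary hydroxyl, giving (4R)-4-hydroxy-4-methyldodec-11-en-2-yl 4-methylbenzenesulfonate F3. KOtBu closes (2R)-2,4-dimethyl-2-(oct-7-en-1-yl)oxetane F4 by Williamson etherification, with the tertiary C–O bond untouched. The known Lewis-acid perhydrolysis of oxetanes (H2O2/Et2O, TMSOTf, −78 °C) opens F4 at the tertiary carbon with inversion to (4S)-4-hydroperoxy-4-methyldodec-11-en-2-ol F5. 2-Methoxypropene/PPTS masks the OOH as (4S)-4-[(2-methoxypropan-2-yl)peroxy]-4-methyldodec-11-en-2-ol F6. Dess–Martin oxidation gives (4S)-4-[(2-methoxypropan-2-yl)peroxy]-4-methyldodec-11-en-2-one F7. Aqueous AcOH removes the ketal, and the freed hydroperoxy ketone 9 closes to 10.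

**Step 6 (C3 configuration).** Risk: the substrate bias between methyl and the chain at C5 is weak, so the dr may be near 1:1; the free hemiketal may also ionise poorly. The fallback moves face selection to a chiral reagent; it sets out from 10 and comes back at 12. MeOH/PPTS converts 10 into (5S)-3-methoxy-3,5-dimethyl-5-(oct-7-en-1-yl)-1,2-dioxolane F8. The chlorotitanium enolate of (S)-3-acetyl-4-isopropyl-1,3-thiazolidine-2-thione (TiCl4, i-Pr2NEt, CH2Cl2) is added to the peroxycarbenium ion released from F8 by SnCl4 at −78 °C. This gives 1-[(4S)-4-isopropyl-2-thioxo-1,3-thiazolidin-3-yl]-2-[(3R,5S)-3,5-dimethyl-5-(oct-7-en-1-yl)-1,2-dioxolan-3-yl]ethan-1-one F9. The sense of induction is not known in advance, so the auxiliary antipode is chosen in a two-run screen. MeOH/imidazole methanolysis then gives 12 and returns the auxiliary.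

**Step 8 (borane and palladium chemistry next to a peroxide, labile iodotriene).** Risk: reduction of the O–O bond by the borane or by zerovalent palladium, and isomerisation of the triene. The fallback installs the triene before any peroxide exists; it sets out from 6 and comes back at 16. 6 is hydroborated with 9-BBN-H to 9-{8-[(2R)-2-methyloxiran-2-yl]octyl}-9-borabicyclo[3.3.1]nonane F10 and coupled with 14 (Pd(dppf)Cl2, aq NaOH) to (R)-2-[(8E,10E,12E)-hexadeca-8,10,12-trien-1-yl]-2-methyloxirane F11. F11 is then taken through the same four operations as in steps 3–6: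
- carbonylation to (R)-4-[(8E,10E,12E)-hexadeca-8,10,12-trien-1-yl]-4-methyloxetan-2-one F12;
- methylenation to (R)-2-[(8E,10E,12E)-hexadeca-8,10,12-trien-1-yl]-2-methyl-4-methylideneoxetane F13;
- perhydrolytic ring expansion through (4S,13E,15E,17E)-4-hydroperoxy-4-methylicosa-13,15,17-trien-2-one F14 to (5S)-5-[(8E,10E,12E)-hexadeca-8,10,12-trien-1-yl]-3,5-dimethyl-1,2-dioxolan-3-ol F15;
- ketene acetal addition through {[(5S)-5-[(8E,10E,12E)-hexadeca-8,10,12-trien-1-yl]-3,5-dimethyl-1,2-dioxolan-3-yl]oxy}trimethylsilane F16 to 16.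

16 is then saponified on its own (LiOH, THF/H2O) to 17.

## Further compounds

F1 | step 5 | (R)-4-hydroxy-4-methyldodec-11-en-2-one | C=CCCCCCC[C@@](C)(O)CC(C)=O
F2 | step 5 | (4R)-4-methyldodec-11-ene-2,4-diol (C2 epimers) | C=CCCCCCC[C@@](C)(O)CC(C)O
F3 | step 5 | (4R)-4-hydroxy-4-methyldodec-11-en-2-yl 4-methylbenzenesulfonate | C=CCCCCCC[C@@](C)(O)CC(C)OS(=O)(=O)c1ccc(C)cc1
F4 | step 5 | (2R)-2,4-dimethyl-2-(oct-7-en-1-yl)oxetane (C4 epimers) | C=CCCCCCC[C@]1(C)CC(C)O1
F5 | step 5 | (4S)-4-hydroperoxy-4-methyldodec-11-en-2-ol | C=CCCCCCC[C@](C)(OO)CC(C)O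
F6 | step 5 | (4S)-4-[(2-methoxypropan-2-yl)peroxy]-4-methyldodec-11-en-2-ol | C=CCCCCCC[C@](C)(OOC(C)(C)OC)CC(C)O
F7 | step 5 | (4S)-4-[(2-methoxypropan-2-yl)peroxy]-4-methyldodec-11-en-2-one | C=CCCCCCC[C@](C)(OOC(C)(C)OC)CC(C)=O
F8 | step 6 | (5S)-3-methoxy-3,5-dimethyl-5-(oct-7-en-1-yl)-1,2-dioxolane (C3 epimers) | C=CCCCCCC[C@@]1(C)CC(C)(OC)OO1
F9 | step 6 | 1-[(4S)-4-isopropyl-2-thioxo-1,3-thiazolidin-3-yl]-2-[(3R,5S)-3,5-dimethyl-5-(oct-7-en-1-yl)-1,2-dioxolan-3-yl]ethan-1-one | C=CCCCCCC[C@@]1(C)C[C@](C)(CC(=O)N2[C@@H](C(C)C)CSC2=S)OO1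
F10 | step 8 | 9-{8-[(2R)-2-methyloxiran-2-yl]octyl}-9-borabicyclo[3.3.1]nonane | C1CCC2CCCC1B2CCCCCCCC[C@]1(C)CO1
F11 | step 8 | (R)-2-[(8E,10E,12E)-hexadeca-8,10,12-trien-1-yl]-2-methyloxirane | CC/C=C/C=C/C=C/CCCCCCCC[C@]1(C)CO1
F12 | step 8 | (R)-4-[(8E,10E,12E)-hexadeca-8,10,12-trien-1-yl]-4-methyloxetan-2-one | CC/C=C/C=C/C=C/CCCCCCCC[C@]1(C)CC(=O)O1
F13 | step 8 | (R)-2-[(8E,10E,12E)-hexadeca-8,10,12-trien-1-yl]-2-methyl-4-methylideneoxetane | CC/C=C/C=C/C=C/CCCCCCCC[C@]1(C)CC(=C)O1
F14 | step 8 | (4S,13E,15E,17E)-4-hydroperoxy-4-methylicosa-13,15,17-trien-2-one | CC/C=C/C=C/C=C/CCCCCCCC[C@](C)(OO)CC(C)=O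
F15 | step 8 | (5S)-5-[(8E,10E,12E)-hexadeca-8,10,12-trien-1-yl]-3,5-dimethyl-1,2-dioxolan-3-ol (C3 epimers) | CC/C=C/C=C/C=C/CCCCCCCC[C@@]1(C)CC(C)(O)OO1
F16 | step 8 | {[(5S)-5-[(8E,10E,12E)-hexadeca-8,10,12-trien-1-yl]-3,5-dimethyl-1,2-dioxolan-3-yl]oxy}trimethylsilane | CC/C=C/C=C/C=C/CCCCCCCC[C@@]1(C)CC(C)(O[Si](C)(C)C)OO1
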